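**Retrosynthetic overview**

1. Aryl–prenyl C–C bonds (made first): diiodide 1 + prenylstannane 2 ⇒ (through mono-coupled 3) diprenyl methyl ester 4, by double Stille coupling.
2. Ester switch: 4 ⇒ free hydroxy acid 5 (saponification).
3. Key disconnection (made last): the acyl C–O bond to the tertiary carbinol oxygen. Acid 5 and (R)-terpinen-4-ol 6 are joined after activation with 2,4,6-trichlorobenzoyl chloride 7: mixed anhydride 8 releases oxoketene 9 from its phenoxide, and 6 captures 9 to give target 10.
4. Stereochemistry: the single stereocentre is bought in 6 (chiral pool); its C–O bond is never broken.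
5. Rings: none is formed; the benzene ring comes from 1 and the cyclohexene ring from 6.

Assumption: (R)-(−)-terpinen-4-ol 6 is purchased at ≥98% ee (checked by chiral GC; a lot of lower ee is enriched by preparative chiral chromatography before use).

**Route**

Step 1
Reactants: 1 methyl 4-hydroxy-3,5-diiodobenzoate; 2 tributyl(3-methylbut-2-en-1-yl)stannane
Product: 4 methyl 4-hydroxy-3,5-bis(3-methylbut-2-en-1-yl)benzoate, via mono-prenylated iodide 3 (not isolated)
Conditions: Pd(PPh3)4 (10 mol%), 2 (3.2 equiv), degassed DMF, 90 °C, 16 h; chromatography on SiO2 containing 10% K2CO3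
Reagents that add atoms: none
Why: Stille cross-coupling, in which zerovalent palladium inserts into each aryl C–I bond, the prenyl group is transferred from tin and reductive elimination at the less hindered primary allyl terminus gives the linear prenyl arene twice (the free phenol is tolerated; one sacrificial equivalent of 2 covers protodestannylation); no stereocentre is formed.

Step 2
Reactants: 4 methyl 4-hydroxy-3,5-bis(3-methylbut-2-en-1-yl)benzoate
Product: 5 4-hydroxy-3,5-bis(3-methylbut-2-en-1-yl)benzoic acid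
Conditions: KOH (6 equiv), MeOH/H2O 4:1, 70 °C, 6 h; then 1 M HCl to pH 3 at 0 °C
Reagents that add atoms: potassium hydroxide, [K+].[OH-]
Why: Saponification (acyl–oxygen cleavage by hydroxide), slow but clean for a para-hydroxybenzoate at 70 °C; the prenyl groups are inert to base, and cold dilute acid on work-up avoids chroman formation.

Step 3
Reactants: 5 4-hydroxy-3,5-bis(3-methylbut-2-en-1-yl)benzoic acid; 6 (R)-(−)-terpinen-4-ol, i.e. (1R)-4-methyl-1-(propan-2-yl)cyclohex-3-en-1-ol; 7 2,4,6-trichlorobenzoyl chloride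
Product: 10 (1R)-4-methyl-1-(propan-2-yl)cyclohex-3-en-1-yl 4-hydroxy-3,5-bis(3-methylbut-2-en-1-yl)benzoate, via mixed anhydride 8 (not isolated), via oxoketene 9 (not isolated)
Conditions: 2-tert-butyl-1,1,3,3-tetramethylguanidine (BTMG, 1.0 equiv), THF (0.05 M), 4 Å molecular sieves, 0 °C, then 7 (1.05 equiv), 1 h; then 6 (2.0 equiv); then BTMG (1.05 equiv) by syringe pump over 3 h, 0 °C → rt; NaHCO3 wash, SiO2
Reagents that add atoms: none
Why: Proposed new method: a protecting-group-free esterification in which the free phenol is the trigger, since deprotonation of mixed anhydride 8 by the hindered guanidine gives a phenoxide whose para oxygen lone pair expels 2,4,6-trichlorobenzoate (E1cB, dissociative acyl transfer) to form the sp-hybridised, acylium-like oxoketene 9, which the tertiary alcohol 6 can reach where addition–elimination at a phenoxide-deactivated carbonyl cannot; re-aromatisation drives O–H addition across the ketene, the two flanking prenyl groups and the slow base addition keep phenoxide self-acylation down, and the C–O bond at the stereocentre of 6 is never broken so (R) is carried over unchanged; the closest known reaction types are the E1cB hydrolysis of activated aryl 4-hydroxybenzoates through this kind of oxoketene, the capture of acylketenes by tertiary alcohols, and the Yamaguchi mixed-anhydride esterification.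

**Compound list**

1 | methyl 4-hydroxy-3,5-diiodobenzoate | COC(=O)c1cc(I)c(O)c(I)c1 | starting material
2 | tributyl(3-methylbut-2-en-1-yl)stannane | CCCC[Sn](CCCC)(CCCC)CC=C(C)C | starting material
3 | methyl 4-hydroxy-3-iodo-5-(3-methylbut-2-en-1-yl)benzoate | COC(=O)c1cc(I)c(O)c(CC=C(C)C)c1 | intermediate (not isolated)
4 | methyl 4-hydroxy-3,5-bis(3-methylbut-2-en-1-yl)benzoate | COC(=O)c1cc(CC=C(C)C)c(O)c(CC=C(C)C)c1 | intermediate
5 | 4-hydroxy-3,5-bis(3-methylbut-2-en-1-yl)benzoic acid | OC(=O)c1cc(CC=C(C)C)c(O)c(CC=C(C)C)c1 | intermediate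
6 | (R)-(−)-terpinen-4-ol, (1R)-4-methyl-1-(propan-2-yl)cyclohex-3-en-1-ol | O[C@@]1(C(C)C)CC=C(C)CC1 | starting material
7 | 2,4,6-trichlorobenzoyl chloride | O=C(Cl)c1c(Cl)cc(Cl)cc1Cl | starting material
8 | 4-hydroxy-3,5-bis(3-methylbut-2-en-1-yl)benzoic 2,4,6-trichlorobenzoic anhydride | CC(C)=CCc1cc(C(=O)OC(=O)c2c(Cl)cc(Cl)cc2Cl)cc(CC=C(C)C)c1O | intermediate (not isolated)
9 | 2,6-bis(3-methylbut-2-en-1-yl)-4-(oxomethylidene)cyclohexa-2,5-dien-1-one (para-oxoketene) | O=C=C1C=C(CC=C(C)C)C(=O)C(CC=C(C)C)=C1 | intermediate (not isolated)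
10 | (1R)-4-methyl-1-(propan-2-yl)cyclohex-3-en-1-yl 4-hydroxy-3,5-bis(3-methylbut-2-en-1-yl)benzoate | CC(C)=CCc1cc(C(=O)O[C@@]2(C(C)C)CC=C(C)CC2)cc(CC=C(C)C)c1O | target

**Totals**

Total step count: 3. Longest linear sequence: 3 steps (1 → 4 → 5 → 10); alcohol 6 enters in the last step.

**Steps most likely to fail, with fallbacks**

Step 3 (the proposed oxoketene acyl transfer). The risks are depside oligomers from phenoxide capture of 9, a slow elimination, or return of 5 if traces of water win. The fallback uses known chemistry, sets out from 5 and comes back at 10. Acid 5 is silylated on both oxygens (TBSOTf, 2,6-lutidine, CH2Cl2, 0 °C) to tert-butyldimethylsilyl 4-[(tert-butyldimethylsilyl)oxy]-3,5-bis(3-methylbut-2-en-1-yl)benzoate F1. The labile silyl ester alone is cleaved (K2CO3, MeOH/THF/H2O, 0 °C) to 4-[(tert-butyldimethylsilyl)oxy]-3,5-bis(3-methylbut-2-en-1-yl)benzoic acid F2. 1,1′-Carbonyldiimidazole in THF converts it into the acyl imidazolide {4-[(tert-butyldimethylsilyl)oxy]-3,5-bis(3-methylbut-2-en-1-yl)phenyl}(1H-imidazol-1-yl)methanone F3. The lithium alkoxide of 6 (n-BuLi, THF, −78 °C → rt) is acylated by F3 to the silyl-protected ester (1R)-4-methyl-1-(propan-2-yl)cyclohex-3-en-1-yl 4-[(tert-butyldimethylsilyl)oxy]-3,5-bis(3-methylbut-2-en-1-yl)benzoate F4. Tetrabutylammonium fluoride buffered with AcOH (THF, 0 °C) frees the phenol and returns to the route at 10.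

Step 1 (double Stille prenylation). The risks are partial transfer of the branched 1,1-dimethylallyl isomer, loss of 2 to the acidic phenol, and an incomplete second coupling. The fallback sets out from 1 and comes back at 4, replacing prenyl transfer by transfer of the symmetrical allyl group followed by olefin metathesis. Coupling of 1 with allyltributylstannane (Pd(PPh3)4, DMF, 90 °C) runs through methyl 4-hydroxy-3-iodo-5-(prop-2-en-1-yl)benzoate F5 to methyl 4-hydroxy-3,5-di(prop-2-en-1-yl)benzoate F6. Cross-metathesis with excess 2-methylbut-2-ene (second-generation Grubbs catalyst RuCl2(=CHPh)(PCy3)(H2IMes), CH2Cl2, 40 °C) then passes through methyl 4-hydroxy-3-(3-methylbut-2-en-1-yl)-5-(prop-2-en-1-yl)benzoate F7 and returns to the route at 4.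

Step 2 (saponification). The risks are a sluggish reaction, because the phenoxide deactivates the ester carbonyl, and chroman formation if acidification is careless. The fallback sets out from 4 and comes back at 5, attacking the methyl carbon instead of the carbonyl: LiI (4 equiv) in refluxing EtOAc cleaves the methyl ester by iodide displacement at the methyl group, and dilute citric acid work-up gives 5; no new compound is made on this way (none F0).

**Further compounds**

F1 | step 3 | tert-butyldimethylsilyl 4-[(tert-butyldimethylsilyl)oxy]-3,5-bis(3-methylbut-2-en-1-yl)benzoate | CC(C)=CCc1cc(C(=O)O[Si](C)(C)C(C)(C)C)cc(CC=C(C)C)c1O[Si](C)(C)C(C)(C)C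
F2 | step 3 | 4-[(tert-butyldimethylsilyl)oxy]-3,5-bis(3-methylbut-2-en-1-yl)benzoic acid | CC(C)=CCc1cc(C(=O)O)cc(CC=C(C)C)c1O[Si](C)(C)C(C)(C)C
F3 | step 3 | {4-[(tert-butyldimethylsilyl)oxy]-3,5-bis(3-methylbut-2-en-1-yl)phenyl}(1H-imidazol-1-yl)methanone | CC(C)=CCc1cc(C(=O)n2ccnc2)cc(CC=C(C)C)c1O[Si](C)(C)C(C)(C)C
F4 | step 3 | (1R)-4-methyl-1-(propan-2-yl)cyclohex-3-en-1-yl 4-[(tert-butyldimethylsilyl)oxy]-3,5-bis(3-methylbut-2-en-1-yl)benzoate | CC(C)=CCc1cc(C(=O)O[C@@]2(C(C)C)CC=C(C)CC2)cc(CC=C(C)C)c1O[Si](C)(C)C(C)(C)C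
F5 | step 1 | methyl 4-hydroxy-3-iodo-5-(prop-2-en-1-yl)benzoate | COC(=O)c1cc(I)c(O)c(CC=C)c1
F6 | step 1 | methyl 4-hydroxy-3,5-di(prop-2-en-1-yl)benzoate | COC(=O)c1cc(CC=C)c(O)c(CC=C)c1
F7 | step 1 | methyl 4-hydroxy-3-(3-methylbut-2-en-1-yl)-5-(prop-2-en-1-yl)benzoate | COC(=O)c1cc(CC=C)c(O)c(CC=C(C)C)c1
F0 | step 2 | none | none
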